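**Plan**

1. The last cuts are the C6 ester C–O bond and the C9-OH/C8=CH2 pair; the pair is the allylic transposition product of a C8=C9 alkene, which leads back to the 4β,6α-diol (jaeschkeanadiol).
2. Key cut: C1–C10 and C8=C9 are cut together, removing C9–C10 as a vinylphosphonium two-carbon unit; what remains is a cyclopentane with a tertiary-radical precursor at C1 and a methyl ketone at C8.
3. The feature that allows this: C1 is a quaternary carbon with only carbon neighbours (an ideal tertiary radical site), and C9–C10 is an isolated two-carbon bridge in the seven-membered ring between C1 and the methyl-bearing C8, so radical addition at C10 followed by ylide olefination at C9 closes that ring in one operation.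
4. Earlier cuts: C6–C7 (acetone aldol) and C1–C5 (intramolecular aldol), back to the keto aldehyde obtained by ozonolytic cleavage of the ring alkene of (S)-terpinen-4-ol.
5. Forward order: the six-membered ring of the terpene is cleaved and re-closed as the five-membered ring, the side chain is added, the seven-membered ring is closed by the radical/Wittig annulation, then epoxidation, esterification and epoxide-to-allylic-alcohol transposition.
6. Stereochemistry: C4 from terpinen-4-ol; C5 by equilibration (formyl trans to isopropyl); C6 by D-proline; C1 by radical attack anti to the C5 side chain; C9 by C6-OH-directed epoxidation and a stereoretentive epoxide opening.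

Key step: step 7

Assumption: (S)-(+)-terpinen-4-ol is used as commercial material of high enantiomeric purity.
Locants are those of the daucane skeleton: C1 (quaternary, methyl C15), C2, C3, C4 (carbinol with isopropyl), C5 (ring-fusion CH), C6, C7, C8 (with C14), C9, C10. β is the face of the C4 oxygen (and of C15 in the target); α is the face of H-5.

**Route**

Step 1
Reactants: 1 (S)-(+)-terpinen-4-ol
Product: 2 (S)-terpinen-4-ol triethylsilyl ether
Conditions: TESOTf, 2,6-lutidine, CH2Cl2, 0 °C to rt
Reagents that add atoms: triethylsilyl trifluoromethanesulfonate, CC[Si](CC)(CC)OS(=O)(=O)C(F)(F)F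
Why: Silyl triflate silylation of a hindered tertiary alcohol; it masks the hydroxyl that would otherwise sit β to the aldehyde made in step 2 (retro-aldol, dehydration), and the stereocentre is untouched.

Step 2
Reactants: 2 (S)-terpinen-4-ol triethylsilyl ether
Product: 4 (3S)-6-oxo-3-(propan-2-yl)-3-(triethylsilyloxy)heptanal, via secondary ozonide 3 (not isolated)
Conditions: O3, CH2Cl2, −78 °C; then Me2S, −78 °C to rt
Reagents that add atoms: ozone, [O-][O+]=O
Why: Ozonolysis with reductive work-up cleaves the trisubstituted ring alkene to an open 1,6-keto aldehyde that keeps the carbinol stereocentre (future C4).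

Step 3
Reactants: 4 (3S)-6-oxo-3-(propan-2-yl)-3-(triethylsilyloxy)heptanal
Product: 5 2-hydroxy-2-methyl-5-(propan-2-yl)-5-(triethylsilyloxy)cyclopentane-1-carbaldehyde (formyl at C5, hydroxyl at C1 and silyloxy at C4 all β; isopropyl and C1 methyl α)
Conditions: L-proline (20 mol %), DMSO, rt
Reagents that add atoms: none
Why: Proline-catalysed intramolecular aldol addition (5-enolexo, aldehyde enamine onto the methyl ketone) closes the cyclopentane; C5 and C1 can equilibrate through enamine and retro-aldol pathways, so the aldol should settle with the formyl group trans to isopropyl and hydrogen-bonded cis to the new hydroxyl, and the C1 configuration is erased in step 7 in any case.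

Step 4
Reactants: 5 cyclopentane aldol aldehyde; 6 acetone
Product: 7 (4S)-4-hydroxy-4-[2-hydroxy-2-methyl-5-(propan-2-yl)-5-(triethylsilyloxy)cyclopentyl]butan-2-one (6S in daucane locants)
Conditions: D-proline (30 mol %), acetone/DMSO 1:4, rt
Reagents that add atoms: none
Why: Proline-catalysed direct aldol reaction; the acetone enamine adds to the α-branched aldehyde through the hydrogen-bonded chair transition state, and D-proline is the antipode that should give the 6S carbinol under catalyst control.

Step 5
Reactants: 7 β-hydroxy ketone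
Product: 8 (4S)-4-(triethylsilyloxy)-4-[2-hydroxy-2-methyl-5-(propan-2-yl)-5-(triethylsilyloxy)cyclopentyl]butan-2-one
Conditions: TESCl, imidazole, CH2Cl2, 0 °C
Reagents that add atoms: chlorotriethylsilane, CC[Si](Cl)(CC)CC
Why: Silylation of the secondary C6 hydroxyl in preference to the tertiary C1 hydroxyl, which is kept free for step 6.

Step 6
Reactants: 8 bis-silyl ether with free C1 hydroxyl
Product: 10 cesium oxalate of the C1 tertiary alcohol of 8, via methyl oxalate 9 (not isolated)
Conditions: ClC(O)CO2Me, Et3N, DMAP, CH2Cl2, 0 °C to rt; then CsOH·H2O (1 equiv), THF/H2O, rt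
Reagents that add atoms: methyl chlorooxoacetate, COC(=O)C(Cl)=O; cesium hydroxide, [Cs+].[OH-]
Why: Acylation of the tertiary alcohol by the reactive oxalyl chloride half ester and mild saponification of the activated methyl ester give the stable oxalate salt used as a tertiary-radical precursor.

Step 7
Reactants: 10 cesium oxalate; 11 vinyltriphenylphosphonium bromide
Product: 13 4,6-bis-O-triethylsilyl-daucane-8-ene-4β,6α-diol (trans-fused bicycle; C15 β, H-5 α), via phosphonium ylide 12 (not isolated)
Conditions: [Ir(dF(CF3)ppy)2(dtbbpy)]PF6 (2 mol %), anhydrous DMSO, 4 Å MS, blue LEDs (450 nm), rt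
Reagents that add atoms: none
Why: Proposed new method: the photoexcited trivalent iridium complex oxidises the oxalate, two molecules of CO2 are lost and the tertiary C1 radical adds to the β-carbon of the vinylphosphonium salt (C1–C10); the adduct radical is reduced by the divalent iridium complex to ylide 12 (radical–polar crossover), which undergoes an intramolecular Wittig reaction with the C8 methyl ketone (C8=C9). The closest known reactions are the photoredox Giese addition of tertiary radicals from cesium oxalates, the three-component photoredox radical addition/Wittig olefination with vinylphosphonium salts, and the anionic Michael–Wittig annulation of vinylphosphonium salts; new is their union into a ring-forming annulation. The seven-membered ring closes in the Wittig step by 7-exo-trig attack of the ylide carbon C9 on the ketone carbon, and the ring permits only the cis alkene. C1 is the only new stereocentre and is set by the substrate: the planar radical is attacked on the α face, anti to the adjacent C5 side chain, which places C10 trans to C6 (trans ring fusion) and the methyl group β. The step needs the ylide to olefinate faster than it is protonated or enolises the β-silyloxy ketone; the anhydrous, base-free medium, the lower acidity of the ketone compared with the phosphonium salt and the intramolecular delivery should secure this.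

Step 8
Reactants: 13 bis-silyl ether
Product: 14 daucane-8-ene-4β,6α-diol (jaeschkeanadiol)
Conditions: HF·pyridine, THF/pyridine, 0 °C to rt
Reagents that add atoms: none
Why: Fluoride-mediated cleavage of both triethylsilyl ethers; the trisubstituted alkene and the tertiary alcohol tolerate buffered HF.

Step 9
Reactants: 14 jaeschkeanadiol
Product: 15 8α,9α-epoxydaucane-4β,6α-diol
Conditions: VO(acac)2 (5 mol %), t-BuOOH, CH2Cl2, 0 °C to rt
Reagents that add atoms: tert-butyl hydroperoxide, CC(C)(C)OO
Why: Hydroxyl-directed vanadium-catalysed epoxidation; the homoallylic 6α-hydroxyl delivers the peroxide oxygen to the α face of the C8=C9 alkene, which fixes the later 9α C–O bond.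

Step 10
Reactants: 16 4-hydroxybenzoic acid
Product: 18 4-(tert-butyldimethylsilyloxy)benzoic acid, via bis-silylated benzoate 17 (not isolated)
Conditions: TBSCl (2.2 equiv), imidazole, DMF, rt; then AcOH/THF/H2O, rt
Reagents that add atoms: tert-butyldimethylsilyl chloride, CC(C)(C)[Si](C)(C)Cl
Why: Silylation of both acidic hydroxyls followed by selective hydrolysis of the labile silyl ester leaves the phenol protected.

Step 11
Reactants: 15 epoxy diol; 18 4-(tert-butyldimethylsilyloxy)benzoic acid
Product: 19 8α,9α-epoxydaucane-4β,6α-diol 6-[4-(tert-butyldimethylsilyloxy)benzoate]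
Conditions: DCC, DMAP, CH2Cl2, rt
Reagents that add atoms: none
Why: Steglich esterification; the secondary C6 hydroxyl is the only acylable one (the tertiary C4 hydroxyl is inert), and the neutral conditions spare the epoxide.

Step 12
Reactants: 19 epoxy ester
Product: 20 4,9-bis-O-trimethylsilyl ferugin tert-butyldimethylsilyl (phenol) ether
Conditions: TMSOTf, 2,6-lutidine, toluene, −78 °C; then DBU, −78 °C to rt
Reagents that add atoms: trimethylsilyl trifluoromethanesulfonate, C[Si](C)(C)OS(=O)(=O)C(F)(F)F
Why: Silyl triflate/amidine isomerisation of an epoxide to an allylic silyl ether: the tertiary C8–O bond opens and the hindered base removes the most accessible proton (C14 methyl) to give the exocyclic alkene, while the C9–O bond is never broken so the 9α configuration is kept; the C4 hydroxyl is silylated in passing.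

Step 13
Reactants: 20 tris-silyl ether
Product: 21 ferugin
Conditions: HF·pyridine, THF/pyridine, 0 °C to rt
Reagents that add atoms: none
Why: Global desilylation with buffered fluoride removes the two trimethylsilyl ethers and the aryl silyl ether without touching the ester, the allylic alcohol or the exocyclic alkene.

**Compound list**

1 | (S)-(+)-terpinen-4-ol | CC1=CC[C@](O)(C(C)C)CC1 | starting material
2 | (S)-terpinen-4-ol triethylsilyl ether | CC1=CC[C@](O[Si](CC)(CC)CC)(C(C)C)CC1 | intermediate
3 | secondary ozonide of 2 | CC12CC[C@@](O[Si](CC)(CC)CC)(C(C)C)CC(OO1)O2 | intermediate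
4 | (3S)-6-oxo-3-(propan-2-yl)-3-(triethylsilyloxy)heptanal | CC(=O)CC[C@@](O[Si](CC)(CC)CC)(C(C)C)CC=O | intermediate
5 | 2-hydroxy-2-methyl-5-(propan-2-yl)-5-(triethylsilyloxy)cyclopentane-1-carbaldehyde (CHO, C1-OH and OSiEt3 cis) | O=C[C@@H]1[C@@](C)(CC[C@@]1(O[Si](CC)(CC)CC)C(C)C)O | intermediate
6 | acetone | CC(C)=O | starting material
7 | (4S)-4-hydroxy-4-[2-hydroxy-2-methyl-5-(propan-2-yl)-5-(triethylsilyloxy)cyclopentyl]butan-2-one | CC(=O)C[C@H](O)[C@@H]1[C@@](C)(CC[C@@]1(O[Si](CC)(CC)CC)C(C)C)O | intermediate
8 | C6 triethylsilyl ether of 7 | CC(=O)C[C@H](O[Si](CC)(CC)CC)[C@@H]1[C@@](C)(CC[C@@]1(O[Si](CC)(CC)CC)C(C)C)O | intermediate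
9 | methyl oxalate of the C1 hydroxyl of 8 | CC(=O)C[C@H](O[Si](CC)(CC)CC)[C@@H]1[C@@](C)(CC[C@@]1(O[Si](CC)(CC)CC)C(C)C)OC(=O)C(=O)OC | intermediate
10 | cesium oxalate of the C1 hydroxyl of 8 | CC(=O)C[C@H](O[Si](CC)(CC)CC)[C@@H]1[C@@](C)(CC[C@@]1(O[Si](CC)(CC)CC)C(C)C)OC(=O)C(=O)[O-].[Cs+] | intermediate
11 | vinyltriphenylphosphonium bromide | C=C[P+](c1ccccc1)(c1ccccc1)c1ccccc1.[Br-] | starting material
12 | phosphonium ylide (C10 α on C1, C15 β) | CC(=O)C[C@H](O[Si](CC)(CC)CC)[C@@H]1[C@](C)(CC[C@@]1(O[Si](CC)(CC)CC)C(C)C)CC=P(c1ccccc1)(c1ccccc1)c1ccccc1 | intermediate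
13 | 4,6-bis-O-triethylsilyl-daucane-8-ene-4β,6α-diol | C1=C(C)C[C@H](O[Si](CC)(CC)CC)[C@@H]2[C@](C)(CC[C@@]2(O[Si](CC)(CC)CC)C(C)C)C1 | intermediate
14 | daucane-8-ene-4β,6α-diol (jaeschkeanadiol) | C1=C(C)C[C@H](O)[C@@H]2[C@](C)(CC[C@@]2(O)C(C)C)C1 | intermediate
15 | 8α,9α-epoxydaucane-4β,6α-diol | C[C@@]13C[C@H](O)[C@@H]2[C@](C)(CC[C@@]2(O)C(C)C)C[C@@H]1O3 | intermediate
16 | 4-hydroxybenzoic acid | OC(=O)c1ccc(O)cc1 | starting material
17 | tert-butyldimethylsilyl 4-(tert-butyldimethylsilyloxy)benzoate | CC(C)(C)[Si](C)(C)OC(=O)c1ccc(O[Si](C)(C)C(C)(C)C)cc1 | intermediate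
18 | 4-(tert-butyldimethylsilyloxy)benzoic acid | OC(=O)c1ccc(O[Si](C)(C)C(C)(C)C)cc1 | intermediate
19 | 8α,9α-epoxydaucane-4β,6α-diol 6-[4-(tert-butyldimethylsilyloxy)benzoate] | C[C@@]13C[C@H](OC(=O)c4ccc(O[Si](C)(C)C(C)(C)C)cc4)[C@@H]2[C@](C)(CC[C@@]2(O)C(C)C)C[C@@H]1O3 | intermediate
20 | 4,9-bis-O-trimethylsilyl ferugin phenol tert-butyldimethylsilyl ether | C=C1C[C@H](OC(=O)c2ccc(O[Si](C)(C)C(C)(C)C)cc2)[C@@H]2[C@](C)(CC[C@@]2(O[Si](C)(C)C)C(C)C)C[C@@H]1O[Si](C)(C)C | intermediate
21 | ferugin | C=C1C[C@H](OC(=O)c2ccc(O)cc2)[C@@H]2[C@](C)(CC[C@@]2(O)C(C)C)C[C@@H]1O | target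

**Step count and risks**

Total step count: 13. Longest linear sequence: 12 (steps 1 to 9 and 11 to 13).

Steps most likely to fail:

- Step 7. The ylide may be quenched by protonation or by enolisation of the ketone before it olefinates, the adduct radical may not be reduced efficiently, or the seven-membered ring closure may be slow. Fallback with known chemistry: from 10, photoredox Giese addition to vinylboronic acid pinacol ester (same iridium photocatalyst, DMF/H2O) should give the pinacol boronate F1 with the same anti facial selectivity at C1. Oxidation with NaBO3 gives the primary alcohol F2, and Dess–Martin periodinane gives the keto aldehyde F3. Intramolecular McMurry coupling (TiCl3, Zn–Cu, DME, reflux; low-valent titanium) then closes C8=C9 and returns to the route at 13.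

- Step 4. Addition to the aldehyde flanked by two quaternary carbons may be sluggish, which would allow amine-mediated dehydration or retro-aldol opening of the β-hydroxy aldehyde and erode catalyst control at C6. Fallback: from 5, asymmetric methallylboration with B-methallyldiisopinocampheylborane (the antipode that gives the 6S carbinol; Et2O, −78 °C, then NaOH/H2O2) gives the homoallylic alcohol F4. TESCl/imidazole gives its C6 silyl ether F5, and ozonolysis of the 1,1-disubstituted alkene (O3, CH2Cl2, −78 °C; Me2S) gives the methyl ketone and returns to the route at 8.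

- Step 3. The tertiary aldol may dehydrate to the conjugated enal under amine catalysis, or C5 may settle in the wrong configuration. Fallback: from 4, deliberate aldol condensation (piperidine, AcOH, benzene, reflux) gives the enal F6, and Weitz–Scheffer epoxidation (H2O2, NaOH, MeOH) gives the epoxy aldehyde F7. Reductive opening of the α,β-epoxy carbonyl at C5 with Cp2TiCl (trivalent titanium, from Cp2TiCl2 and Zn; THF/MeOH), followed by protonation and equilibration at C5, gives the β-hydroxy aldehyde and returns to the route at 5.

Further compounds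
F1 | step 7 | (4S)-4-(triethylsilyloxy)-4-[2-methyl-2-(2-(pinacolboryl)ethyl)-5-(propan-2-yl)-5-(triethylsilyloxy)cyclopentyl]butan-2-one | CC(=O)C[C@H](O[Si](CC)(CC)CC)[C@@H]1[C@](C)(CC[C@@]1(O[Si](CC)(CC)CC)C(C)C)CCB1OC(C)(C)C(C)(C)O1
F2 | step 7 | primary alcohol from F1 (2-hydroxyethyl on C1) | CC(=O)C[C@H](O[Si](CC)(CC)CC)[C@@H]1[C@](C)(CC[C@@]1(O[Si](CC)(CC)CC)C(C)C)CCO
F3 | step 7 | keto aldehyde from F2 (2-oxoethyl on C1) | CC(=O)C[C@H](O[Si](CC)(CC)CC)[C@@H]1[C@](C)(CC[C@@]1(O[Si](CC)(CC)CC)C(C)C)CC=O
F4 | step 4 | (1S)-1-[2-hydroxy-2-methyl-5-(propan-2-yl)-5-(triethylsilyloxy)cyclopentyl]-3-methylbut-3-en-1-ol | C=C(C)C[C@H](O)[C@@H]1[C@@](C)(CC[C@@]1(O[Si](CC)(CC)CC)C(C)C)O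
F5 | step 4 | C6 triethylsilyl ether of F4 | C=C(C)C[C@H](O[Si](CC)(CC)CC)[C@@H]1[C@@](C)(CC[C@@]1(O[Si](CC)(CC)CC)C(C)C)O
F6 | step 3 | (5R)-2-methyl-5-(propan-2-yl)-5-(triethylsilyloxy)cyclopent-1-ene-1-carbaldehyde | O=CC1=C(C)CC[C@@]1(O[Si](CC)(CC)CC)C(C)C
F7 | step 3 | 1,2-epoxide of F6 (epoxide oxygen cis to the silyloxy group) | O=C[C@@]12O[C@]1(C)CC[C@@]2(O[Si](CC)(CC)CC)C(C)C
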